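**Retrosynthetic overview**

1. The pyrone is attached last, by palladium-catalysed allylation of 4-hydroxy-6-methyl-2-pyrone at its ring carbon between the two oxygenated carbons with allylic alcohol 25. Diol 25 comes from an sp3–sp2 Suzuki coupling of ring boronate 14 with (E)-alkenyl iodide 24, which forms the chain bond CH2–C(CH3)= nearest the ring.
2. The cyclohexane is closed at the bond between the ring carbon that carries the exocyclic methylene and the ring CH that carries the side chain, by a 6-exo vinyl-radical cyclization onto a temporary cyclic alkenylboronate (11 to 12).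
3. Enabling feature: the carbinol oxygen and the first side-chain CH2 stand cis-1,3 on the cyclohexane, separated only by the C(CH3)2 carbon, so an O–B–C bridge (a six-membered 1,2-oxaborinine, after closure a 2-oxa-3-borabicyclo[3.3.1]nonane) can tie them. The C=CH2 on the neighbouring ring carbon is what a vinyl radical from a 2-bromoalkene leaves behind.
4. Ring order: oxaborinine (boron-tethered ring-closing metathesis), then the carbocycle (key step), then the boron ring is enlarged by one CH2 (Matteson) and excised in the Suzuki step, which frees the carbinol. The pyrone ring is bought.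
5. Stereochemistry: the carbinol centre comes from an enantioselective iridium-catalysed tert-prenylation, and the ring CH centre is relayed from it through the boron bridge. Both (E)-trisubstituted alkenes are made in fragment 24.

Key step: step 5

Remark (assumption): in step 3 the sense of induction is taken to follow the ligand antipode; the SEGPHOS antipode that delivers the (4S)-alcohol is meant.

**Route**

Step 1
Reactants: 1 2-bromoprop-2-en-1-ol; 2 triethyl orthoacetate
Product: 4 ethyl 4-bromopent-4-enoate, via mixed ketene acetal 3 (not isolated)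
Conditions: 2 (4 equiv), EtCO2H (cat.), 140 °C, EtOH distilled off
Reagents that add atoms: none
Why: Johnson–Claisen rearrangement; the ketene acetal formed by orthoester exchange should undergo the [3,3] shift that puts the 2-bromoallyl unit on the acetate α-carbon, and no stereocentre is formed.

Step 2
Reactants: 4 ethyl 4-bromopent-4-enoate
Product: 5 4-bromopent-4-en-1-ol
Conditions: LiAlH4, Et2O, 0 °C; aq. NaOH work-up
Reagents that add atoms: none
Why: hydride reduction of the ester at 0 °C should leave the 1,1-disubstituted bromoalkene untouched; no stereocentre is formed.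

Step 3
Reactants: 5 4-bromopent-4-en-1-ol; 6 3-methylbuta-1,2-diene
Product: 8 (4S)-7-bromo-3,3-dimethylocta-1,7-dien-4-ol, via 4-bromopent-4-enal 7 (not isolated)
Conditions: [Ir(cod)Cl]2 (2.5 mol %), SEGPHOS (5 mol %), 4-cyano-3-nitrobenzoic acid (10 mol %), Cs2CO3 (20 mol %), 6 (3 equiv), PhMe, 60 °C, sealed tube
Reagents that add atoms: none
Why: iridium-catalysed transfer-hydrogenative tert-prenylation (Krische allylation type); the alcohol is dehydrogenated to 7, the iridium hydride adds to the allene, and the 1,1-dimethylallyl iridium adds through its substituted terminus within the chiral ligand sphere, which sets the (4S) carbinol centre by catalyst control.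

Step 4
Reactants: 8 (4S)-7-bromo-3,3-dimethylocta-1,7-dien-4-ol; 9 dibutyl ethenylboronate
Product: 11 (6S)-6-(3-bromobut-3-en-1-yl)-2-butoxy-5,5-dimethyl-5,6-dihydro-2H-1,2-oxaborinine, via mixed vinylboronate 10 (not isolated)
Conditions: 9 (1.2 equiv), PhMe, 60 °C, reduced pressure (n-BuOH removed); then second-generation Grubbs catalyst (5 mol %), PhMe, 80 °C, argon purge
Reagents that add atoms: none
Why: boron-tethered ring-closing metathesis; transesterification ties the vinylboron unit to the carbinol oxygen and metathesis with the vinyl group on the quaternary carbon closes the six-membered ring with a necessarily cis alkene, while the hindered, electron-poor 2-bromoalkene should stay a spectator and the carbinol centre is not touched.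

Step 5
Reactants: 11 (6S)-6-(3-bromobut-3-en-1-yl)-2-butoxy-5,5-dimethyl-5,6-dihydro-2H-1,2-oxaborinine
Product: 12 (1S,5R)-3-butoxy-9,9-dimethyl-6-methylidene-2-oxa-3-borabicyclo[3.3.1]nonane
Conditions: Bu3SnH (1.3 equiv) and AIBN (0.2 equiv) added by syringe pump over 6 h, PhH, 80 °C, 0.01 M; non-aqueous work-up
Reagents that add atoms: none
Why: Bu3Sn• abstracts bromine from the 2-bromoalkene, the σ-vinyl radical adds to the ring alkene carbon next to the gem-dimethyl carbon, and the α-boryl radical so formed takes hydrogen from Bu3SnH and carries the chain. The closest known reaction types are the vinyl-radical cyclization of 2-bromo-1,6- and 1,7-dienes with tin hydride and radical cyclizations onto alkenylboronic esters, including boron-tethered ones. The carbocycle closes in the 6-exo-trig mode and becomes one ring of a 2-oxa-3-borabicyclo[3.3.1]nonane. The new ring CH centre is controlled by the carbinol centre through the temporary ring: the two-carbon arm that carries the radical can reach only the face of the oxaborinine to which it is attached, so oxygen and the CH2B carbon must end cis-1,3, the only arrangement a three-atom O–B–C bridge allows. The step needs 6-exo over 7-endo closure, which boron secures because attack β to boron gives the stabilised α-boryl radical, and it needs ring closure to outrun reduction of the vinyl radical, which slow addition of the hydride at high dilution secures.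

Step 6
Reactants: 12 (1S,5R)-3-butoxy-9,9-dimethyl-6-methylidene-2-oxa-3-borabicyclo[3.3.1]nonane
Product: 14 (1S,6R)-3-butoxy-10,10-dimethyl-7-methylidene-2-oxa-3-borabicyclo[4.3.1]decane, via chloromethyl borate complex 13 (not isolated)
Conditions: BrCH2Cl (1.5 equiv), n-BuLi (1.3 equiv), THF, −78 °C to rt
Reagents that add atoms: bromochloromethane, ClCBr
Why: Matteson homologation; LiCH2Cl adds to boron and the ring CH2, the only carbon ligand on boron, should migrate with loss of chloride, which inserts one CH2 and enlarges the boron ring without touching either stereocentre.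

Step 7
Reactants: 15 methyl acetoacetate; 16 1-bromobut-2-yne
Product: 18 methyl 3-oxooct-6-ynoate, via acetoacetate dianion 17 (not isolated)
Conditions: NaH, THF, 0 °C; n-BuLi, 0 °C; 16, 0 °C to rt; 1 M HCl
Reagents that add atoms: none
Why: γ-alkylation of the acetoacetate dianion; the more basic terminal carbanion should displace the propargylic bromide by SN2, and no stereocentre is formed.

Step 8
Reactants: 18 methyl 3-oxooct-6-ynoate
Product: 20 methyl (2Z)-3-[(diethoxyphosphoryl)oxy]oct-2-en-6-ynoate, via sodium enolate 19 (not isolated)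
Conditions: NaH, Et2O, 0 °C; ClP(O)(OEt)2, 0 °C to rt
Reagents that add atoms: diethyl chlorophosphate, CCOP(=O)(Cl)OCC
Why: O-phosphorylation of the chelated sodium enolate of a β-keto ester, which should fix the (Z) enol phosphate geometry (phosphate cis to the ester).

Step 9
Reactants: 20 methyl (2Z)-3-[(diethoxyphosphoryl)oxy]oct-2-en-6-ynoate
Product: 21 methyl (2E)-3-methyloct-2-en-6-ynoate
Conditions: Me2CuLi (from CuI and 2 MeLi), Et2O, −78 to −45 °C
Reagents that add atoms: lithium dimethylcuprate, [Li+].C[Cu-]C
Why: cuprate substitution of the β-phosphoryloxy enoate by addition–elimination with retention, which should give the (E) trisubstituted alkene; the unactivated internal alkyne is inert to the cuprate at this temperature.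

Step 10
Reactants: 21 methyl (2E)-3-methyloct-2-en-6-ynoate
Product: 22 (2E)-3-methyloct-2-en-6-yn-1-ol
Conditions: i-Bu2AlH (2.2 equiv), CH2Cl2, −78 °C; aq. potassium sodium tartrate
Reagents that add atoms: none
Why: 1,2-reduction of the enoate to the allylic alcohol, which should leave the alkene geometry and the alkyne intact.

Step 11
Reactants: 22 (2E)-3-methyloct-2-en-6-yn-1-ol
Product: 24 (2E,6E)-7-iodo-3-methylocta-2,6-dien-1-ol, via alkenylzirconocene 23 (not isolated)
Conditions: Cp2Zr(H)Cl (2.5 equiv), THF, rt then 45 °C; I2, THF, 0 °C; aqueous work-up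
Reagents that add atoms: iodine, II
Why: hydrozirconation–iodination; syn addition of Zr–H across the 2-alkyne, equilibrated by the excess hydride so that zirconium sits on the methyl-bearing carbon, followed by iodinolysis with retention should give the (E)-2-iodoalkene, the first equivalent of hydride being used up by the hydroxyl group.

Step 12
Reactants: 14 (1S,6R)-3-butoxy-10,10-dimethyl-7-methylidene-2-oxa-3-borabicyclo[4.3.1]decane; 24 (2E,6E)-7-iodo-3-methylocta-2,6-dien-1-ol
Product: 25 (2E,6E)-9-[(1R,3S)-3-hydroxy-2,2-dimethyl-6-methylidenecyclohexyl]-3,7-dimethylnona-2,6-dien-1-ol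
Conditions: Pd(OAc)2 (5 mol %), SPhos (10 mol %), K3PO4 (3 equiv), PhMe/H2O 10:1, 80 °C
Reagents that add atoms: none
Why: sp3–sp2 Suzuki–Miyaura coupling; aqueous base opens the boron ring to the primary alkyl borate, which transmetalates to the alkenylpalladium iodide, and reductive elimination should proceed with retention of the (E) geometry and release the ring carbinol as the free alcohol.

Step 13
Reactants: 25 (2E,6E)-9-[(1R,3S)-3-hydroxy-2,2-dimethyl-6-methylidenecyclohexyl]-3,7-dimethylnona-2,6-dien-1-ol; 26 4-hydroxy-6-methyl-2H-pyran-2-one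
Product: 27 sartorypyrone D, 4-hydroxy-3-[(2E,6E)-9-[(1R,3S)-3-hydroxy-2,2-dimethyl-6-methylidenecyclohexyl]-3,7-dimethylnona-2,6-dien-1-yl]-6-methyl-2H-pyran-2-one
Conditions: Pd(PPh3)4 (5 mol %), 26 (2 equiv), THF, 65 °C
Reagents that add atoms: none
Why: Tsuji–Trost allylation with an allylic alcohol that the acidic pyrone itself activates; the soft pyrone carbon should attack the unsubstituted terminus of the π-allyl palladium to give the linear (E) product, any O-allyl ether re-ionising to the C-allylated pyrone, and the non-allylic ring carbinol is inert.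

**Compound list**

1 | 2-bromoprop-2-en-1-ol | C=C(Br)CO | starting material
2 | triethyl orthoacetate | CC(OCC)(OCC)OCC | starting material
3 | 2-bromo-3-[(1-ethoxyethenyl)oxy]prop-1-ene (mixed ketene acetal) | C=C(OCC)OCC(Br)=C | intermediate
4 | ethyl 4-bromopent-4-enoate | C=C(Br)CCC(=O)OCC | intermediate
5 | 4-bromopent-4-en-1-ol | C=C(Br)CCCO | intermediate
6 | 3-methylbuta-1,2-diene | CC(C)=C=C | starting material
7 | 4-bromopent-4-enal | C=C(Br)CCC=O | intermediate
8 | (4S)-7-bromo-3,3-dimethylocta-1,7-dien-4-ol | C=C(Br)CC[C@H](O)C(C)(C)C=C | intermediate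
9 | dibutyl ethenylboronate | C=CB(OCCCC)OCCCC | starting material
10 | butyl (4S)-7-bromo-3,3-dimethylocta-1,7-dien-4-yl ethenylboronate | C=C(Br)CC[C@H](OB(OCCCC)C=C)C(C)(C)C=C | intermediate
11 | (6S)-6-(3-bromobut-3-en-1-yl)-2-butoxy-5,5-dimethyl-5,6-dihydro-2H-1,2-oxaborinine | C=C(Br)CC[C@@H]1OB(OCCCC)C=CC1(C)C | intermediate
12 | (1S,5R)-3-butoxy-9,9-dimethyl-6-methylidene-2-oxa-3-borabicyclo[3.3.1]nonane | C=C1CC[C@@H]2OB(OCCCC)C[C@H]1C2(C)C | intermediate
13 | lithium (1S,5R)-3-butoxy-3-(chloromethyl)-9,9-dimethyl-6-methylidene-2-oxa-3-boranuidabicyclo[3.3.1]nonane | [Li+].C=C1CC[C@@H]2O[B-](OCCCC)(CCl)C[C@H]1C2(C)C | intermediate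
14 | (1S,6R)-3-butoxy-10,10-dimethyl-7-methylidene-2-oxa-3-borabicyclo[4.3.1]decane | C=C1CC[C@@H]2OB(OCCCC)CC[C@H]1C2(C)C | intermediate
15 | methyl acetoacetate | CC(=O)CC(=O)OC | starting material
16 | 1-bromobut-2-yne | CC#CCBr | starting material
17 | sodium lithium dianion of methyl acetoacetate | [Na+].[Li+].C=C([O-])C=C([O-])OC | intermediate
18 | methyl 3-oxooct-6-ynoate | CC#CCCC(=O)CC(=O)OC | intermediate
19 | sodium (Z)-enolate of methyl 3-oxooct-6-ynoate | [Na+].CC#CCC/C([O-])=C/C(=O)OC | intermediate
20 | methyl (2Z)-3-[(diethoxyphosphoryl)oxy]oct-2-en-6-ynoate | CC#CCC/C(OP(=O)(OCC)OCC)=C/C(=O)OC | intermediate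
21 | methyl (2E)-3-methyloct-2-en-6-ynoate | CC#CCC/C(C)=C/C(=O)OC | intermediate
22 | (2E)-3-methyloct-2-en-6-yn-1-ol | CC#CCC/C(C)=C/CO | intermediate
23 | O,C-bis(chlorozirconocene) derivative of (2E,6E)-3-methylocta-2,6-dien-1-ol, zirconium on oxygen and on the methyl-bearing alkene carbon 7 | C/C(=C\CC/C(C)=C/CO[Zr](Cl)(C1C=CC=C1)C1C=CC=C1)[Zr](Cl)(C1C=CC=C1)C1C=CC=C1 | intermediate
24 | (2E,6E)-7-iodo-3-methylocta-2,6-dien-1-ol | C/C(I)=C\CC/C(C)=C/CO | intermediate
25 | (2E,6E)-9-[(1R,3S)-3-hydroxy-2,2-dimethyl-6-methylidenecyclohexyl]-3,7-dimethylnona-2,6-dien-1-ol | C=C1CC[C@H](O)C(C)(C)[C@@H]1CC/C(C)=C/CC/C(C)=C/CO | intermediate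
26 | 4-hydroxy-6-methyl-2H-pyran-2-one | Cc1cc(O)cc(=O)o1 | starting material
27 | sartorypyrone D | C=C1CC[C@H](O)C(C)(C)[C@@H]1CC/C(C)=C/CC/C(C)=C/Cc1c(O)cc(C)oc1=O | target

**Step count and risks**

Total steps: 13. Longest linear sequence: 8 (steps 1 to 6, 12 and 13).

Steps most likely to fail:

1. Step 5. The vinyl radical may be reduced before it closes the ring, or the alkenylboronate may be lost by hydrolysis or protodeboronation under the radical conditions, so that no bicyclic boronate forms. The fallback replaces the boron bridge by a carbon bridge; it sets out from 8 and comes back at 25. Alcohol 8 is acylated with acryloyl chloride (Et3N, DMAP, CH2Cl2, 0 °C) to the acrylate ester F1. Ring-closing metathesis (second-generation Grubbs catalyst, PhMe, 80 °C) should give the α,β-unsaturated δ-lactone F2. The vinyl radical (Bu3SnH, AIBN, PhH, 80 °C, slow addition) then adds 6-exo in conjugate fashion to the lactone β-carbon next to the gem-dimethyl carbon, giving the bridged lactone F3 with the same enforced cis relationship. LiAlH4 (THF, 0 °C) opens it to the diol F4. The primary alcohol is converted selectively (I2, PPh3, imidazole, CH2Cl2, 0 °C) into the iodo alcohol F5. Copper-catalysed borylation (B2pin2, CuI, PPh3, LiOMe, DMF, rt) gives the pinacol boronate F6, which is coupled with 24 under the conditions of step 12 to give 25.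

2. Step 6. In the bridged borate complex an alkoxy group may migrate instead of the ring CH2, or the butoxy ligand may be lost to adventitious water, which stops the homologation. The fallback takes boron out of the ring before homologation; it sets out from 12 and comes back at 25. Boronate 12 is opened with pinacol (Et2O, MgSO4, rt) to the hydroxy pinacol boronate F7. The freed carbinol is silylated (TBSOTf, 2,6-lutidine, CH2Cl2, 0 °C) to the silyl ether F8. The one-carbon homologation is run on this acyclic ester (BrCH2Cl, n-BuLi, THF, −78 °C to rt) to give the homologated pinacol boronate F9. Suzuki coupling with 24 as in step 12 gives the silyl-protected diol F10, and Bu4NF (THF, rt) removes the silyl group to give 25.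

3. Step 13. O-allylation, double allylation at the pyrone carbon or erosion of the alkene geometry through the π-allyl palladium intermediate may compete with clean mono-C-allylation. The fallback builds the pyrone ring on the chain instead of alkylating it; it sets out from 25 and comes back at 27. The primary allylic alcohol of 25 is converted (CBr4, PPh3, CH2Cl2, −20 °C, the hindered ring carbinol being left) into the allylic bromide F11. SN2 alkylation of the sodium enolate of methyl acetoacetate (NaH, THF, 0 °C to rt) gives the β-keto ester F12 as a mixture of epimers at a centre that is lost later. Deprotonation with LiN(i-Pr)2 (3.2 equiv, THF, −78 to 0 °C) and γ-acetylation with N-methoxy-N-methylacetamide give the 3,5-dioxo ester F13. Lactonization (DBU, PhMe, 80 °C) with loss of methanol closes the 4-hydroxy-2-pyrone and gives 27.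

**Further compounds**

F1 | step 5 | (4S)-7-bromo-3,3-dimethylocta-1,7-dien-4-yl prop-2-enoate | C=C(Br)CC[C@H](OC(=O)C=C)C(C)(C)C=C
F2 | step 5 | (6S)-6-(3-bromobut-3-en-1-yl)-5,5-dimethyl-5,6-dihydro-2H-pyran-2-one | C=C(Br)CC[C@@H]1OC(=O)C=CC1(C)C
F3 | step 5 | (1S,5R)-9,9-dimethyl-6-methylidene-2-oxabicyclo[3.3.1]nonan-3-one | C=C1CC[C@@H]2OC(=O)C[C@H]1C2(C)C
F4 | step 5 | (1S,3R)-3-(2-hydroxyethyl)-2,2-dimethyl-4-methylidenecyclohexan-1-ol | C=C1CC[C@H](O)C(C)(C)[C@@H]1CCO
F5 | step 5 | (1S,3R)-3-(2-iodoethyl)-2,2-dimethyl-4-methylidenecyclohexan-1-ol | C=C1CC[C@H](O)C(C)(C)[C@@H]1CCI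
F6 | step 5 | (1S,3R)-2,2-dimethyl-4-methylidene-3-[2-(4,4,5,5-tetramethyl-1,3,2-dioxaborolan-2-yl)ethyl]cyclohexan-1-ol | C=C1CC[C@H](O)C(C)(C)[C@@H]1CCB1OC(C)(C)C(C)(C)O1
F7 | step 6 | (1S,3R)-2,2-dimethyl-4-methylidene-3-[(4,4,5,5-tetramethyl-1,3,2-dioxaborolan-2-yl)methyl]cyclohexan-1-ol | C=C1CC[C@H](O)C(C)(C)[C@@H]1CB1OC(C)(C)C(C)(C)O1
F8 | step 6 | tert-butyl{[(1S,3R)-2,2-dimethyl-4-methylidene-3-[(4,4,5,5-tetramethyl-1,3,2-dioxaborolan-2-yl)methyl]cyclohexyl]oxy}dimethylsilane | C=C1CC[C@H](O[Si](C)(C)C(C)(C)C)C(C)(C)[C@@H]1CB1OC(C)(C)C(C)(C)O1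
F9 | step 6 | tert-butyl{[(1S,3R)-2,2-dimethyl-4-methylidene-3-[2-(4,4,5,5-tetramethyl-1,3,2-dioxaborolan-2-yl)ethyl]cyclohexyl]oxy}dimethylsilane | C=C1CC[C@H](O[Si](C)(C)C(C)(C)C)C(C)(C)[C@@H]1CCB1OC(C)(C)C(C)(C)O1
F10 | step 6 | (2E,6E)-9-[(1R,3S)-3-{[tert-butyl(dimethyl)silyl]oxy}-2,2-dimethyl-6-methylidenecyclohexyl]-3,7-dimethylnona-2,6-dien-1-ol | C=C1CC[C@H](O[Si](C)(C)C(C)(C)C)C(C)(C)[C@@H]1CC/C(C)=C/CC/C(C)=C/CO
F11 | step 13 | (1S,3R)-3-[(3E,7E)-9-bromo-3,7-dimethylnona-3,7-dien-1-yl]-2,2-dimethyl-4-methylidenecyclohexan-1-ol | C=C1CC[C@H](O)C(C)(C)[C@@H]1CC/C(C)=C/CC/C(C)=C/CBr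
F12 | step 13 | methyl (4E,8E)-2-acetyl-11-[(1R,3S)-3-hydroxy-2,2-dimethyl-6-methylidenecyclohexyl]-5,9-dimethylundeca-4,8-dienoate (both epimers at the ester α-carbon) | C=C1CC[C@H](O)C(C)(C)[C@@H]1CC/C(C)=C/CC/C(C)=C/CC(C(C)=O)C(=O)OC
F13 | step 13 | methyl (4E,8E)-11-[(1R,3S)-3-hydroxy-2,2-dimethyl-6-methylidenecyclohexyl]-5,9-dimethyl-2-(3-oxobutanoyl)undeca-4,8-dienoate (both epimers at the ester α-carbon) | C=C1CC[C@H](O)C(C)(C)[C@@H]1CC/C(C)=C/CC/C(C)=C/CC(C(=O)CC(C)=O)C(=O)OC
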